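## Retrosynthetic overview

1. Late stage: the C9 carbonyl comes from Riley oxidation of an 8-ketone, the O–C10 bond from oxa-Michael addition of the chalcone phenol to a 1-aryl-aristol-9-en-8-one, the chalcone C=C from a Claisen–Schmidt condensation, and the cyclopropane (C11) from 2-diazopropane addition to the C6=C7 bond of a bicyclic 6,9-dien-8-one.
2. Key disconnection: C5–C10 and C7–C8 of ring B, formed together by an intramolecular Michael–Claisen [3+3] annulation of the methyl ketone/alk-2-ynoate 16, which closes rings A and B in one operation; the extra C6 oxygen is then removed by a Stork–Danheiser transposition that also creates the C6=C7 enone needed for cyclopropanation.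
3. Enabling feature: in ring B (C5–C6–C7–C8–C9–C10) C5 and C7 both flank C6, and C8 and C10 both flank C9, so with a temporary carbonyl at C6 and C9≡C10 at the alkyne level ring B is a cyclohexane-1,3-dione retron (C5/C7 = α/α′ carbons of one ketone, C10 = Michael carbon, C8 = ester carbon); the quaternary C5 blocks aromatisation and the C4 methyl controls C5.
4. Precursor 16 comes from (R)-citronellic acid (source of C4, the only purchased stereocentre), methyl propiolate (C8–C10) and the bis-allyl ether of 2',6'-dihydroxy-4'-methoxyacetophenone, joined by a Nicholas arylation.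
5. Ring order: arene (bought) → rings A and B (step 8) → cyclopropane (step 11) → dihydrofuran ring (step 13).

Key step: step 8

Remark (numbering): aristolane numbering is used for the terpenoid part: C1 benzylic CH, C2, C3, C4 (CH–CH3), C5 (quaternary C–CH3), C6 and C7 (cyclopropane CH), C8 and C9 (C=O), C10 (C–O), C11 (CMe2). Ar = 3-acetyl-6-methoxy-2,4-bis(prop-2-enyloxy)phenyl.

Remark (configuration): the target SMILES is read as ring fusion A/B cis (O on C10 syn to the C5 methyl), the C4 and C5 methyl groups cis, the aryl on C1 syn to O-10, and the cyclopropane on the opposite face.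

Assumption: the epimers at the carbon that becomes C5 (from step 1) and at C1 (from steps 4 and 6) are carried on unseparated, because C5 is enolised in step 8 and C1 is equilibrated in step 13; these centres are left undefined in the SMILES. Cobalt complexes are written with formal Co–C single bonds and Co=C=O carbonyl ligands.

## Route

Step 1
Reactants: 1 (R)-citronellic acid [(3R)-3,7-dimethyloct-6-enoic acid]; 2 iodomethane
Product: 3 (3R)-2,3,7-trimethyloct-6-enoic acid (both C2 epimers)
Conditions: LDA (2.2 equiv), THF, −78 to 0 °C; MeI, −78 °C to rt; aq. HCl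
Reagents that add atoms: iodomethane, CI
Why: α-Alkylation of a carboxylic acid dianion; the new C2 centre (later C5) forms as a mixture that is erased by enolisation in step 8, and the C3 methyl stereocentre (later C4) is not touched.

Step 2
Reactants: 3 (3R)-2,3,7-trimethyloct-6-enoic acid; 4 methyllithium
Product: 5 (4R)-3,4,8-trimethylnon-7-en-2-one (both C3 epimers)
Conditions: MeLi (2.2 equiv), Et2O, 0 °C to rt; H2O
Reagents that add atoms: methyllithium, [Li]C
Why: Addition of MeLi to the lithium carboxylate gives a stable gem-dialkoxide that collapses to the methyl ketone only on aqueous work-up (classical acid-to-methyl-ketone conversion); no stereocentre is set.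

Step 3
Reactants: 5 (4R)-3,4,8-trimethylnon-7-en-2-one; 6 ozone
Product: 7 (4R)-4,5-dimethyl-6-oxoheptanal (both C5 epimers)
Conditions: O3, CH2Cl2, −78 °C; Me2S, −78 °C to rt
Reagents that add atoms: ozone, [O-][O+]=O
Why: Ozonolysis with reductive work-up cleaves the only C=C bond and leaves the ketone untouched; no stereocentre is set.

Step 4
Reactants: 7 (4R)-4,5-dimethyl-6-oxoheptanal; 8 methyl propiolate
Product: 9 methyl (7R)-4-hydroxy-7,8-dimethyl-9-oxodec-2-ynoate (epimers at C4 and C8)
Conditions: 8, LiHMDS, THF, −78 °C; then 7, −78 °C; AcOH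
Reagents that add atoms: methyl propiolate, C#CC(=O)OC
Why: 1,2-Addition of a lithium acetylide to an aldehyde; at −78 °C the weakly basic propiolate acetylide should add to the aldehyde and not to the methyl ketone, and the carbinol centre formed as a mixture is destroyed in step 6.

Step 5
Reactants: 10 1-(2,6-dihydroxy-4-methoxyphenyl)ethan-1-one; 11 allyl bromide
Product: 12 1-[4-methoxy-2,6-bis(prop-2-enyloxy)phenyl]ethan-1-one
Conditions: K2CO3, DMF, 60 °C
Reagents that add atoms: allyl bromide, C=CCBr
Why: Williamson etherification of both phenols; the allyl ethers mask the oxygen that would otherwise add to the ynoate and leave a neutral, symmetric Friedel–Crafts nucleophile with two equivalent free positions.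

Step 6
Reactants: 9 methyl (7R)-4-hydroxy-7,8-dimethyl-9-oxodec-2-ynoate; 13 dicobalt octacarbonyl; 12 1-[4-methoxy-2,6-bis(prop-2-enyloxy)phenyl]ethan-1-one
Product: 15 hexacarbonyldicobalt complex of methyl (7R)-4-Ar-7,8-dimethyl-9-oxodec-2-ynoate, via cobalt-complexed propargylic alcohol 14 (not isolated)
Conditions: Co2(CO)8, CH2Cl2, rt; then 12 (2 equiv), BF3·OEt2, −40 to 0 °C
Reagents that add atoms: dicobalt octacarbonyl, O=C=[Co](=C=O)(=C=O)(=C=O)[Co](=C=O)(=C=O)(=C=O)=C=O; arene 12, CC(=O)c1c(OCC=C)cc(OC)cc1OCC=C
Why: Nicholas reaction: BF3 ionises the complexed propargylic alcohol and the Co2(CO)6-stabilised cation alkylates the trialkoxyarene at one of its two equivalent free positions (Friedel–Crafts), the complexed alkyne being protected from conjugate addition; the benzylic centre C1 forms unselectively and is equilibrated in step 13.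

Step 7
Reactants: 15 hexacarbonyldicobalt complex of the aryl ynoate
Product: 16 methyl (7R)-4-Ar-7,8-dimethyl-9-oxodec-2-ynoate (epimers at C4 and C8)
Conditions: Fe(NO3)3·9H2O, EtOH, 0 °C to rt
Reagents that add atoms: none
Why: Oxidative decomplexation of the alkyne–Co2(CO)6 unit by Fe(III) liberates the alk-2-ynoate under non-basic conditions; no stereocentre is changed.

Step 8
Reactants: 16 methyl (7R)-4-Ar-7,8-dimethyl-9-oxodec-2-ynoate
Product: 18 5-Ar-8,8a-dimethyl-6,7,8,8a-tetrahydronaphthalene-1,3(2H,5H)-dione (8,8a-cis-dimethyl; = 1-Ar-11,12,13-trinoraristol-9-ene-6,8-dione; keto–enol tautomers), via Michael adduct 17 (not isolated)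
Conditions: t-BuOK (2.5 equiv), THF/t-BuOH (10:1), 5 mM, 0 °C to rt; then 1 M HCl
Reagents that add atoms: none
Why: Proposed new method: t-BuOK equilibrates the enolates of the methyl ketone; the more substituted C5 enolate adds 6-exo-dig to C10 of the alk-2-ynoate (or of the allenoate formed from it by prototropy, which presents the same electrophilic carbon), and after proton transfer the C7 methyl enolate of the same ketone attacks the ester carbon C8 in a Dieckmann-type Claisen closure that is pulled to completion by deprotonation of the 1,3-diketone formed. The closest known reaction type is the intermolecular t-BuOK-mediated Michael–Claisen [3+3] synthesis of cyclohexane-1,3-diones from methyl ketones and α,β-unsaturated esters (Michael through the branched α-carbon, Claisen through the CH3 group), together with base-mediated intramolecular Michael additions of ketones to alkynoates; new here is an ynoate as two-point electrophile inside one tether, so that two rings form. Ring A closes by the Michael step (6-exo-dig, C5–C10) and ring B by the Claisen step (6-exo-trig at the ester carbonyl, C7–C8). The one new stereocentre that persists, C5, is controlled by C4: allylic 1,3-strain keeps H-4 in the plane of the tetrasubstituted enolate, the tether and the C4 methyl then lie on opposite faces, and C10 can only arrive from the tether face, anti to the C4 methyl, which gives the 4,5-cis-dimethyl relationship. The step needs site selectivity among three enolisable ketone positions and two electrophilic carbons, and ring size secures it: only C5 reaches C10 and only C7 reaches C8 through six-membered transition states, and the aryl methyl ketone, being meta to the side chain, has no strain-free intramolecular partner. The alkyne oxidation level leaves the C9=C10 double bond needed in step 13, and the quaternary C5 prevents aromatisation of ring B to a resorcinol.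

Step 9
Reactants: 18 bicyclic enedione; 19 dimethyl sulfate
Product: 20 5-Ar-3-methoxy-8,8a-dimethyl-6,7,8,8a-tetrahydronaphthalen-1(5H)-one (methyl enol ether on O8, ketone at C6)
Conditions: Me2SO4 (1.1 equiv), K2CO3, acetone, rt
Reagents that add atoms: dimethyl sulfate, COS(=O)(=O)OC
Why: O-Alkylation of the vinylogous carboxylate at the less hindered oxygen (O8; O6 is flanked by the quaternary C5), the usual regiochemistry of enol ether formation from 4,4-disubstituted cyclohexane-1,3-diones; no stereocentre is set.

Step 10
Reactants: 20 methyl enol ether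
Product: 22 8-Ar-4a,5-dimethyl-5,6,7,8-tetrahydronaphthalen-2(4aH)-one (4a,5-cis; = 1-Ar-11,12,13-trinoraristola-6,9-dien-8-one), via allylic alcohol 21 (not isolated)
Conditions: DIBAL-H (1.1 equiv), CH2Cl2, −78 °C; then 1 M HCl, THF, 0 °C
Reagents that add atoms: water, O
Why: Stork–Danheiser transposition: the Lewis-acidic hydride should reduce the most Lewis-basic carbonyl (the vinylogous ester C6=O) faster than the twisted, doubly ortho-substituted aryl ketone, and acid-induced loss of water with hydrolysis of the enol ether moves the carbonyl to C8 and gives the cross-conjugated dienone; the carbinol centre is lost again.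

Step 11
Reactants: 22 cross-conjugated dienone; 23 acetone hydrazone
Product: 26 1-Ar-aristol-9-en-8-one (cyclopropane anti to the C5 methyl), via 2-diazopropane 24 (not isolated), via pyrazoline 25 (not isolated)
Conditions: 23, HgO, KOH (cat.), Et2O, −20 °C, red distillate into 22, CH2Cl2, −78 to 0 °C; then hν (350 nm), benzene, rt
Reagents that add atoms: acetone hydrazone, CC(C)=NN
Why: 1,3-Dipolar cycloaddition of 2-diazopropane to the unhindered C6=C7 bond of the dienone (carbon terminus to the β-carbon C6; the C9=C10 bond is β,β-disubstituted and the aryl ketone is inert) from the face opposite to the angular C5 methyl, then photochemical loss of N2 from the 1-pyrazoline with retention of the cis fusion, sets C6 and C7; the same sequence is the classical way from the parent dienone to aristolone.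

Step 12
Reactants: 26 1-Ar-aristol-9-en-8-one; 27 4-methoxybenzaldehyde
Product: 28 1-{2,4-bis(prop-2-enyloxy)-6-methoxy-3-[(E)-3-(4-methoxyphenyl)prop-2-enoyl]phenyl}aristol-9-en-8-one
Conditions: KOH (aq. 50%), EtOH, rt
Reagents that add atoms: 4-methoxybenzaldehyde, COc1ccc(C=O)cc1
Why: Claisen–Schmidt condensation: the aryl methyl ketone is the only carbonyl with an α-CH on sp3 carbon that can condense (the ring enone has none), and dehydration gives the E-enone; C1 may epimerise through the vinylogous enolate without consequence.

Step 13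
Reactants: 28 bis-allyl chalcone
Product: 30 9-deoxo target (dihydrobenzofuran-fused aristolan-8-one with C9H2), via bisphenol 29 (not isolated)
Conditions: Pd(PPh3)4 (5 mol%), K2CO3, MeOH/THF, rt; pH 5 buffer, 0 °C
Reagents that add atoms: none
Why: Pd(0)-catalysed (Tsuji–Trost-type) deallylation followed by intramolecular 5-exo-trig oxa-Michael addition of the phenoxide next to the side chain to C10; attack should occur on the face of the C9=C10 bond anti to the gem-dimethylcyclopropane (as reagents attack 3-carene), the dihydrofuran can only be cis-fused, and C1 epimerises through the dienolate so that both C1 epimers converge, which sets C10 and C1; the basic medium keeps the chalcone as its phenoxide, and the reaction is stopped early to keep kinetic control.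

Step 14
Reactants: 30 9-deoxo target; 31 selenium dioxide
Product: 32 target (CNP0121765.1)
Conditions: SeO2 (1.5 equiv), 1,4-dioxane/H2O (20:1), 75 °C
Reagents that add atoms: selenium dioxide, O=[Se]=O
Why: Riley oxidation: C9 is the only enolisable position next to the C8 ketone (H-7 is a cyclopropane CH and the chalcone has no α-CH2), so SeO2 should convert the CH2 into the second carbonyl, which also ends the possibility of retro-oxa-Michael reaction; no stereocentre is touched.

## Compound list

1 | (R)-citronellic acid | OC(=O)C[C@H](C)CCC=C(C)C | starting material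
2 | iodomethane | CI | starting material
3 | (3R)-2,3,7-trimethyloct-6-enoic acid (C2 epimers) | OC(=O)C(C)[C@H](C)CCC=C(C)C | intermediate
4 | methyllithium | [Li]C | starting material
5 | (4R)-3,4,8-trimethylnon-7-en-2-one (C3 epimers) | CC(=O)C(C)[C@H](C)CCC=C(C)C | intermediate
6 | ozone | [O-][O+]=O | starting material
7 | (4R)-4,5-dimethyl-6-oxoheptanal (C5 epimers) | CC(=O)C(C)[C@H](C)CCC=O | intermediate
8 | methyl propiolate | C#CC(=O)OC | starting material
9 | methyl (7R)-4-hydroxy-7,8-dimethyl-9-oxodec-2-ynoate (C4, C8 epimers) | CC(=O)C(C)[C@H](C)CCC(O)C#CC(=O)OC | intermediate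
10 | 1-(2,6-dihydroxy-4-methoxyphenyl)ethan-1-one | CC(=O)c1c(O)cc(OC)cc1O | starting material
11 | allyl bromide | C=CCBr | starting material
12 | 1-[4-methoxy-2,6-bis(prop-2-enyloxy)phenyl]ethan-1-one | CC(=O)c1c(OCC=C)cc(OC)cc1OCC=C | intermediate
13 | dicobalt octacarbonyl | O=C=[Co](=C=O)(=C=O)(=C=O)[Co](=C=O)(=C=O)(=C=O)=C=O | starting material
14 | hexacarbonyldicobalt complex of 9 | CC(=O)C(C)[C@H](C)CCC(O)C12C3(C(=O)OC)[Co]1(=C=O)(=C=O)(=C=O)[Co]23(=C=O)(=C=O)=C=O | intermediate
15 | hexacarbonyldicobalt complex of 16 | CC(=O)C(C)[C@H](C)CCC(c1c(OC)cc(OCC=C)c(C(C)=O)c1OCC=C)C12C3(C(=O)OC)[Co]1(=C=O)(=C=O)(=C=O)[Co]23(=C=O)(=C=O)=C=O | intermediate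
16 | methyl (7R)-4-[3-acetyl-6-methoxy-2,4-bis(prop-2-enyloxy)phenyl]-7,8-dimethyl-9-oxodec-2-ynoate (C4, C8 epimers) | CC(=O)C(C)[C@H](C)CCC(C#CC(=O)OC)c1c(OC)cc(OCC=C)c(C(C)=O)c1OCC=C | intermediate
17 | methyl 2-(2-acetyl-6-Ar-2,3-dimethylcyclohexylidene)acetate (2,3-cis-dimethyl; E/Z and C6 epimers) | CC(=O)[C@@]1(C)[C@H](C)CCC(c2c(OC)cc(OCC=C)c(C(C)=O)c2OCC=C)C1=CC(=O)OC | intermediate
18 | 5-Ar-8,8a-dimethyl-6,7,8,8a-tetrahydronaphthalene-1,3(2H,5H)-dione (8,8a-cis; C5 epimers) | C24=CC(=O)CC(=O)[C@@]2(C)[C@H](C)CCC4c1c(OC)cc(OCC=C)c(C(C)=O)c1OCC=C | intermediate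
19 | dimethyl sulfate | COS(=O)(=O)OC | starting material
20 | 5-Ar-3-methoxy-8,8a-dimethyl-6,7,8,8a-tetrahydronaphthalen-1(5H)-one | C24=CC(OC)=CC(=O)[C@@]2(C)[C@H](C)CCC4c1c(OC)cc(OCC=C)c(C(C)=O)c1OCC=C | intermediate
21 | 5-Ar-3-methoxy-8,8a-dimethyl-1,5,6,7,8,8a-hexahydronaphthalen-1-ol | C24=CC(OC)=CC(O)[C@@]2(C)[C@H](C)CCC4c1c(OC)cc(OCC=C)c(C(C)=O)c1OCC=C | intermediate
22 | 8-Ar-4a,5-dimethyl-5,6,7,8-tetrahydronaphthalen-2(4aH)-one (4a,5-cis; C8 epimers) | C24=CC(=O)C=C[C@@]2(C)[C@H](C)CCC4c1c(OC)cc(OCC=C)c(C(C)=O)c1OCC=C | intermediate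
23 | acetone hydrazone | CC(C)=NN | starting material
24 | 2-diazopropane | CC(C)=[N+]=[N-] | intermediate
25 | 1-pyrazoline from 22 (N on C7, CMe2 on C6, anti to the C5 methyl) | C24=CC(=O)[C@@H]5[C@@H](C(C)(C)N=N5)[C@@]2(C)[C@H](C)CCC4c1c(OC)cc(OCC=C)c(C(C)=O)c1OCC=C | intermediate
26 | 1-Ar-aristol-9-en-8-one (C1 epimers) | C24=CC(=O)[C@@H]5[C@@H](C5(C)C)[C@@]2(C)[C@H](C)CCC4c1c(OC)cc(OCC=C)c(C(C)=O)c1OCC=C | intermediate
27 | 4-methoxybenzaldehyde | COc1ccc(C=O)cc1 | starting material
28 | bis-allyl chalcone of 26 | C24=CC(=O)[C@@H]5[C@@H](C5(C)C)[C@@]2(C)[C@H](C)CCC4c1c(OC)cc(OCC=C)c(C(=O)/C=C/c3ccc(OC)cc3)c1OCC=C | intermediate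
29 | bisphenol chalcone (1-[2,4-dihydroxy-6-methoxy-3-(4-methoxycinnamoyl)phenyl]aristol-9-en-8-one) | C24=CC(=O)[C@@H]5[C@@H](C5(C)C)[C@@]2(C)[C@H](C)CCC4c1c(OC)cc(O)c(C(=O)/C=C/c3ccc(OC)cc3)c1O | intermediate
30 | 9-deoxo target (C9H2, C8 ketone, dihydrofuran closed) | COc1ccc(/C=C/C(=O)c2c(O)cc(OC)c3c2O[C@]24CC(=O)[C@@H]5[C@@H](C5(C)C)[C@@]2(C)[C@H](C)CC[C@H]34)cc1 | intermediate
31 | selenium dioxide | O=[Se]=O | starting material
32 | CNP0121765.1 | COc1ccc(/C=C/C(=O)c2c(O)cc(OC)c3c2O[C@]24C(=O)C(=O)[C@@H]5[C@@H](C5(C)C)[C@@]2(C)[C@H](C)CC[C@H]34)cc1 | target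

## Step count and risks

Total step count: 14. Longest linear sequence: 13 steps (steps 1–4 and 6–14, from (R)-citronellic acid); step 5 is the one-step side branch.

Steps most likely to fail:

Step 8 (Proposed new method). The domino may break down in two ways: prototropic isomerisation of the ynoate through the allenoate to the 2,4-dienoate before C–C bond formation, which would leave a hydrogen on C10, or failure of the Claisen closure to follow the Michael addition under one thermodynamic base regime. The fallback uses two separate ring closures of known type. From 16, catalytic Cs2CO3 in t-BuOH/THF at rt should stop after the base-catalysed intramolecular Michael addition of the ketone to the alkynoate and allow isolation of the cyclohexylidene acetate 17. Compound 17 is then cyclised by kinetic deprotonation of the methyl ketone (LiHMDS, 3.3 equiv, THF, −78 to 0 °C; Dieckmann-type acylation, the E/Z enoate equilibrating through its dienolate), which returns to the route at 18.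

Step 10. Chemoselectivity may be lost through over-reduction of the aryl methyl ketone alongside the vinylogous ester. The fallback accepts the over-reduction and corrects it: from 20, excess DIBAL-H (3 equiv, CH2Cl2, −78 °C) reduces both carbonyls, and hydrolysis with PPTS in wet acetone at 0 °C gives the dienone carbinol 8-[3-(1-hydroxyethyl)-6-methoxy-2,4-bis(prop-2-enyloxy)phenyl]-4a,5-dimethyl-5,6,7,8-tetrahydronaphthalen-2(4aH)-one F1. MnO2 (CH2Cl2, rt) then oxidises only the benzylic alcohol and returns to the route at 22.

Step 14. Hot SeO2 may promote oxidative cyclisation of the 2'-hydroxychalcone to a flavone, and acid-promoted retro-oxa-Michael opening may erode the C10 configuration before oxidation. The fallback is a Rubottom sequence that never passes through a free enolate. From 30, TMSOTf/Et3N (CH2Cl2, 0 °C) gives the bis(trimethylsilyl) derivative (C8 silyl enol ether and aryl silyl ether) F2. Epoxidation of the enol ether with DMDO (acetone, −40 °C) and methanolysis (citric acid, MeOH) give the 9-hydroxy-8-ketone F3, and DMP (NaHCO3, CH2Cl2, rt) oxidises it to 32.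

Further compounds
F0 | step 8 | none | none
F1 | step 10 | 8-[3-(1-hydroxyethyl)-6-methoxy-2,4-bis(prop-2-enyloxy)phenyl]-4a,5-dimethyl-5,6,7,8-tetrahydronaphthalen-2(4aH)-one | C24=CC(=O)C=C[C@@]2(C)[C@H](C)CCC4c1c(OC)cc(OCC=C)c(C(C)O)c1OCC=C
F2 | step 14 | bis(trimethylsilyl) derivative of 30 (C8 silyl enol ether, aryl silyl ether) | COc1ccc(/C=C/C(=O)c2c(O[Si](C)(C)C)cc(OC)c3c2O[C@]24C=C(O[Si](C)(C)C)[C@@H]5[C@@H](C5(C)C)[C@@]2(C)[C@H](C)CC[C@H]34)cc1
F3 | step 14 | 9-hydroxy-8-ketone (9-hydroxy derivative of 30) | COc1ccc(/C=C/C(=O)c2c(O)cc(OC)c3c2O[C@]24C(O)C(=O)[C@@H]5[C@@H](C5(C)C)[C@@]2(C)[C@H](C)CC[C@H]34)cc1
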